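**Strategy.** The tetrahydrofuran ring is closed between its methylene carbon C3 and its carbinol carbon C4. C2 is carried at the lactone oxidation level, so that the ring oxygen O1 is the ester oxygen of a simple diazoacetate of (S)-1-(benzyloxy)heptan-2-ol. A chiral dirhodium carboxamidate converts this acyclic ester into the cis-4-benzyloxy-5-pentyl γ-lactone by carbenoid insertion into the C4–H bond, which the oxygen on C4 activates; C4 is set in the same operation. The side chain then enters at the lactone carbonyl C2 as a sparteine-derived lithiated carbamate (C1' stereocentre), and ionic hydrogenation of the hemiketal places it trans to both ring substituents.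

Key step: step 4

Remark: atom labels are O1 (ring oxygen), C2 (ring carbon bearing the side chain), C3 (ring CH2), C4 (ring carbon bearing oxygen), C5 (ring carbon bearing pentyl) and C1' (side-chain carbon bearing the ester oxygen). Rh2(5S-MEPY)4 is dirhodium tetrakis[methyl (5S)-2-oxopyrrolidine-5-carboxylate]. The S ligand series is assumed to favour the 4S lactone, and s-BuLi/(−)-sparteine is assumed to remove the pro-S hydrogen of the carbamate.

**Step 1**
Reactants: 1 (S)-benzyl glycidyl ether
Product: 2 (S)-1-(benzyloxy)heptan-2-ol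
Conditions: n-BuMgBr, CuBr·SMe2 (10 mol%), THF, −40 °C to 0 °C
Reagents that add atoms: butylmagnesium bromide, CCCC[Mg]Br
Why: Copper-catalysed Grignard opening of the terminal epoxide (SN2 at the unsubstituted carbon) should extend the chain to pentyl and leave the stereocentre, the future C5, untouched.

**Step 2**
Reactants: 2 (S)-1-(benzyloxy)heptan-2-ol
Product: 3 (S)-1-(benzyloxy)heptan-2-yl bromoacetate
Conditions: BrCH2COBr, NaHCO3, MeCN, 0 °C
Reagents that add atoms: bromoacetyl bromide, BrCC(Br)=O
Why: Acylation of the secondary alcohol by the acid bromide (nucleophilic acyl substitution) should proceed cleanly with NaHCO3 as HBr scavenger and installs C2 and C3.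

**Step 3**
Reactants: 3 (S)-1-(benzyloxy)heptan-2-yl bromoacetate
Product: 5 (S)-1-(benzyloxy)heptan-2-yl diazoacetate, via N-alkylated ditosylhydrazine 4 (not isolated)
Conditions: TsNHNHTs, DBU, THF, 0 °C
Reagents that add atoms: N,N'-ditosylhydrazine, Cc1ccc(cc1)S(=O)(=O)NNS(=O)(=O)c1ccc(C)cc1
Why: Fukuyama diazoacetate synthesis, in which SN2 alkylation of the ditosylhydrazine anion gives 4 and DBU then expels two sulfinate ions to unveil the diazo group without touching the ester or the stereocentre.

**Step 4**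
Reactants: 5 (S)-1-(benzyloxy)heptan-2-yl diazoacetate
Product: 6 (4S,5S)-4-(benzyloxy)-5-pentyloxolan-2-one
Conditions: Rh2(5S-MEPY)4 (1 mol%), CH2Cl2, reflux, slow addition of 5 over 10 h
Reagents that add atoms: none
Why: Loss of N2 from 5 at the divalent-rhodium carboxamidate gives an electrophilic rhodium carbenoid at C3, which inserts into the C4–H bond through a concerted three-centre transition state, forming the C3–C4 bond and closing the five-membered lactone ring (O1, C2, C3, C4, C5) in a 1,5-insertion mode. The closest known reaction type is the dirhodium carboxamidate-catalysed intramolecular C–H insertion of 2-alkoxyethyl and 1,3-dialkoxypropan-2-yl diazoacetates to 4-alkoxy γ-butyrolactones. The new C4 stereocentre is controlled by the chiral ligand sphere, which selects one of the two diastereotopic C4 hydrogens; the S ligand set is expected to favour the 4S centre and so to reinforce the substrate preference for a cis relation between the benzyloxy group and the C5 pentyl group. The step needs site selectivity for C4–H over the unactivated CH2 of the pentyl chain (also a 1,5 position) and over oxonium ylide formation at the benzyl ether oxygen; donation from the ether oxygen into the C4–H bond, the low electrophilicity of the carboxamidate carbenoid and slow addition should secure it. The C5 stereocentre is not touched.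

**Step 5**
Reactants: 7 dec-9-en-1-ol
Product: 8 dec-9-en-1-yl N,N-diisopropylcarbamate
Conditions: iPr2NCOCl, NaH, THF, reflux
Reagents that add atoms: N,N-diisopropylcarbamoyl chloride, CC(C)N(C(C)C)C(Cl)=O
Why: O-Carbamoylation of the sodium alkoxide (nucleophilic acyl substitution) should install the directing group needed for the later α-lithiation.

**Step 6**
Reactants: 8 dec-9-en-1-yl N,N-diisopropylcarbamate; 6 (4S,5S)-4-(benzyloxy)-5-pentyloxolan-2-one
Product: 10 (1R)-1-[(4S,5S)-4-(benzyloxy)-2-hydroxy-5-pentyloxolan-2-yl]dec-9-en-1-yl N,N-diisopropylcarbamate, via lithiated carbamate 9 (not isolated)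
Conditions: s-BuLi, (−)-sparteine, Et2O, −78 °C, 5 h; then 6, −78 °C; AcOH quench at −78 °C
Reagents that add atoms: none
Why: Hoppe enantioselective deprotonation should remove the pro-S hydrogen next to the carbamate oxygen to give the configurationally stable carbanion 9, whose acylation by the lactone carbonyl with retention sets C1' as R, the lithium hemiketal alkoxide being stable at −78 °C so that no second addition occurs.

**Step 7**
Reactants: 10 (1R)-1-[(4S,5S)-4-(benzyloxy)-2-hydroxy-5-pentyloxolan-2-yl]dec-9-en-1-yl N,N-diisopropylcarbamate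
Product: 12 (1R)-1-[(2R,4S,5S)-4-(benzyloxy)-5-pentyloxolan-2-yl]dec-9-en-1-yl N,N-diisopropylcarbamate, via oxocarbenium ion 11 (not isolated)
Conditions: Et3SiH, BF3·OEt2, CH2Cl2, −78 °C to −20 °C
Reagents that add atoms: none
Why: Ionic hydrogenation of a hemiketal (the reductive deoxygenation used for C-glycosides), in which BF3·OEt2 should ionise 10 to the ring oxocarbenium ion 11 and Et3SiH should attack its envelope from the inside face, cis to the pseudoaxial C4 benzyloxy group and to the C5 pentyl group, which sets C2 as R with the side chain trans to both ring substituents.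

**Step 8**
Reactants: 12 (1R)-1-[(2R,4S,5S)-4-(benzyloxy)-5-pentyloxolan-2-yl]dec-9-en-1-yl N,N-diisopropylcarbamate
Product: 13 (1R)-1-[(2R,4S,5S)-4-(benzyloxy)-5-pentyloxolan-2-yl]dec-9-en-1-ol
Conditions: LiAlH4, THF, reflux
Reagents that add atoms: none
Why: Reductive cleavage of the hindered carbamate by LiAlH4 (hydride attack at the carbamate carbonyl) should free the C1' hydroxyl without touching the benzyl ether, the terminal alkene or any stereocentre.

**Step 9**
Reactants: 13 (1R)-1-[(2R,4S,5S)-4-(benzyloxy)-5-pentyloxolan-2-yl]dec-9-en-1-ol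
Product: 14 (1R)-1-[(2R,4S,5S)-4-(benzyloxy)-5-pentyloxolan-2-yl]dec-9-en-1-yl dodecanoate
Conditions: dodecanoyl chloride, pyridine, DMAP (cat.), CH2Cl2, 0 °C to rt
Reagents that add atoms: dodecanoyl chloride, CCCCCCCCCCCC(Cl)=O
Why: DMAP-catalysed acylation of the only free hydroxyl should give the laurate with retention at C1'.

**Step 10**
Reactants: 14 (1R)-1-[(2R,4S,5S)-4-(benzyloxy)-5-pentyloxolan-2-yl]dec-9-en-1-yl dodecanoate
Product: 15 (1R)-1-[(2R,4S,5S)-4-hydroxy-5-pentyloxolan-2-yl]dec-9-en-1-yl dodecanoate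
Conditions: BCl3, pentamethylbenzene, CH2Cl2, −78 °C; MeOH quench
Reagents that add atoms: none
Why: Lewis-acid debenzylation, in which BCl3 cleaves the benzyl ether at −78 °C while pentamethylbenzene traps the benzyl cation, should spare the laurate ester, the terminal alkene and the ring ether and so release the C4 hydroxyl of the target.

**Compound list**
1 | (S)-benzyl glycidyl ether, (S)-2-[(benzyloxy)methyl]oxirane | C1O[C@@H]1COCc2ccccc2 | starting material
2 | (S)-1-(benzyloxy)heptan-2-ol | O[C@@H](CCCCC)COCc1ccccc1 | intermediate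
3 | (S)-1-(benzyloxy)heptan-2-yl bromoacetate | BrCC(=O)O[C@@H](CCCCC)COCc1ccccc1 | intermediate
4 | (S)-1-(benzyloxy)heptan-2-yl [1,2-bis(p-tolylsulfonyl)hydrazinyl]acetate (not isolated) | Cc1ccc(cc1)S(=O)(=O)NN(CC(=O)O[C@@H](CCCCC)COCc1ccccc1)S(=O)(=O)c1ccc(C)cc1 | intermediate
5 | (S)-1-(benzyloxy)heptan-2-yl diazoacetate | [N-]=[N+]=CC(=O)O[C@@H](CCCCC)COCc1ccccc1 | intermediate
6 | (4S,5S)-4-(benzyloxy)-5-pentyloxolan-2-one (cis lactone) | O=C1C[C@H](OCc2ccccc2)[C@H](CCCCC)O1 | intermediate
7 | dec-9-en-1-ol | C=CCCCCCCCCO | starting material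
8 | dec-9-en-1-yl N,N-diisopropylcarbamate | C=CCCCCCCCCOC(=O)N(C(C)C)C(C)C | intermediate
9 | (S)-1-lithiodec-9-en-1-yl N,N-diisopropylcarbamate, sparteine-bound (not isolated) | C=CCCCCCCC[C@H]([Li])OC(=O)N(C(C)C)C(C)C | intermediate
10 | (1R)-1-[(4S,5S)-4-(benzyloxy)-2-hydroxy-5-pentyloxolan-2-yl]dec-9-en-1-yl N,N-diisopropylcarbamate (hemiketal, both C2 epimers, in equilibrium with the open hydroxy ketone) | C=CCCCCCCC[C@@H](OC(=O)N(C(C)C)C(C)C)C1(O)C[C@H](OCc2ccccc2)[C@H](CCCCC)O1 | intermediate
11 | ring oxocarbenium ion from 10 (C2=O1 cation; C4 S, C5 S, C1' R; not isolated) | C=CCCCCCCC[C@@H](OC(=O)N(C(C)C)C(C)C)C1=[O+][C@@H](CCCCC)[C@@H](OCc2ccccc2)C1 | intermediate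
12 | (1R)-1-[(2R,4S,5S)-4-(benzyloxy)-5-pentyloxolan-2-yl]dec-9-en-1-yl N,N-diisopropylcarbamate | C=CCCCCCCC[C@@H](OC(=O)N(C(C)C)C(C)C)[C@H]1C[C@H](OCc2ccccc2)[C@H](CCCCC)O1 | intermediate
13 | (1R)-1-[(2R,4S,5S)-4-(benzyloxy)-5-pentyloxolan-2-yl]dec-9-en-1-ol | C=CCCCCCCC[C@@H](O)[C@H]1C[C@H](OCc2ccccc2)[C@H](CCCCC)O1 | intermediate
14 | (1R)-1-[(2R,4S,5S)-4-(benzyloxy)-5-pentyloxolan-2-yl]dec-9-en-1-yl dodecanoate | C=CCCCCCCC[C@@H](OC(=O)CCCCCCCCCCC)[C@H]1C[C@H](OCc2ccccc2)[C@H](CCCCC)O1 | intermediate
15 | (1R)-1-[(2R,4S,5S)-4-hydroxy-5-pentyloxolan-2-yl]dec-9-en-1-yl dodecanoate | C=CCCCCCCC[C@@H](OC(=O)CCCCCCCCCCC)[C@H]1C[C@H](O)[C@H](CCCCC)O1 | target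

**Step count.** Total: 10 steps. Longest linear sequence: 9 steps (steps 1–4 and 6–10); step 5 is a one-step side branch.

**Steps most likely to fail**

Step 6. The sparteine-bound carbanion 9 is bulky and basic. Deprotonation of 6 at C3 with β-elimination of benzyl oxide, or sluggish carbonyl addition, may outrun hemiketal formation. Fallback: the C1'–C2 bond is made last under substrate control, setting out from 6. CeCl3-promoted addition of vinylmagnesium bromide (THF, −78 °C) should give the vinyl hemiketal (4S,5S)-4-(benzyloxy)-2-ethenyl-5-pentyloxolan-2-ol F1. Et3SiH/BF3·OEt2 (CH2Cl2, −78 °C) should then give the 2,5-trans vinyl oxolane (2R,4S,5S)-4-(benzyloxy)-2-ethenyl-5-pentyloxolane F2. Ozonolysis (O3, CH2Cl2, −78 °C; PPh3) should give the aldehyde (2R,4S,5S)-4-(benzyloxy)-5-pentyloxolane-2-carbaldehyde F3. Chelation-controlled addition of non-8-en-1-ylmagnesium bromide (MgBr2·OEt2, CH2Cl2, −78 °C) should give the threo alcohol, where the route is rejoined at 13.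

Step 7. The carbamate carbonyl may capture the oxocarbenium ion 11 as a spiro dioxolanylium ion, or 11 may lose the C1' proton. Either would slow the reduction, erode the facial selectivity at C2 or scramble C1'. Fallback: the side-chain oxygen is carried as a non-participating ether, setting out from 7 and 6. Oxidation of 7 (Dess–Martin periodinane, CH2Cl2) gives dec-9-enal F4. Bu3SnLi followed by 1,1'-(azodicarbonyl)dipiperidine gives the acylstannane 1-(tributylstannyl)dec-9-en-1-one F5. Reduction with BINAL-H (the R reagent is expected to be the one that delivers the S carbinol; THF, −78 °C) should give (S)-1-(tributylstannyl)dec-9-en-1-ol F6. MOMCl/iPr2NEt gives (S)-tributyl[1-(methoxymethoxy)dec-9-en-1-yl]stannane F7. Tin–lithium exchange (n-BuLi, THF, −78 °C, retention) gives (S)-[1-(methoxymethoxy)dec-9-en-1-yl]lithium F8, which should add to 6 to give the hemiketal (4S,5S)-4-(benzyloxy)-2-[(1R)-1-(methoxymethoxy)dec-9-en-1-yl]-5-pentyloxolan-2-ol F9. Et3SiH/BF3·OEt2 kept at −78 °C should give (2R,4S,5S)-4-(benzyloxy)-2-[(1R)-1-(methoxymethoxy)dec-9-en-1-yl]-5-pentyloxolane F10. HCl in MeOH removes the methoxymethyl group and returns the route to 13.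

Step 4. The carbenoid may be diverted into the CH2 of the pentyl chain next to C5, or into an oxonium ylide at the benzyl ether oxygen followed by benzyl shift. It may also give the trans lactone if catalyst and substrate preferences oppose each other; the mirror-image catalyst Rh2(5R-MEPY)4 is the first variation. Fallback: the same C3–C4 bond is closed by an intramolecular Reformatsky reaction, setting out from 3. BCl3/pentamethylbenzene (CH2Cl2, −78 °C) should give (S)-1-hydroxyheptan-2-yl bromoacetate F11. Dess–Martin periodinane should give the aldehyde (S)-1-oxoheptan-2-yl bromoacetate F12. SmI2 (THF, −78 °C) should close the ring to the hydroxy lactone (4S,5S)-4-hydroxy-5-pentyloxolan-2-one F13. Its C4 configuration arises under substrate control and would have to be established; only the cis isomer is carried on. Benzyl 2,2,2-trichloroacetimidate with catalytic TfOH then returns the route to 6.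

**Further compounds**
F1 | step 6 | (4S,5S)-4-(benzyloxy)-2-ethenyl-5-pentyloxolan-2-ol | C=CC1(O)C[C@H](OCc2ccccc2)[C@H](CCCCC)O1
F2 | step 6 | (2R,4S,5S)-4-(benzyloxy)-2-ethenyl-5-pentyloxolane | C=C[C@H]1C[C@H](OCc2ccccc2)[C@H](CCCCC)O1
F3 | step 6 | (2R,4S,5S)-4-(benzyloxy)-5-pentyloxolane-2-carbaldehyde | O=C[C@H]1C[C@H](OCc2ccccc2)[C@H](CCCCC)O1
F4 | step 7 | dec-9-enal | C=CCCCCCCCC=O
F5 | step 7 | 1-(tributylstannyl)dec-9-en-1-one | C=CCCCCCCCC(=O)[Sn](CCCC)(CCCC)CCCC
F6 | step 7 | (S)-1-(tributylstannyl)dec-9-en-1-ol | C=CCCCCCCC[C@@H](O)[Sn](CCCC)(CCCC)CCCC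
F7 | step 7 | (S)-tributyl[1-(methoxymethoxy)dec-9-en-1-yl]stannane | C=CCCCCCCC[C@@H](OCOC)[Sn](CCCC)(CCCC)CCCC
F8 | step 7 | (S)-[1-(methoxymethoxy)dec-9-en-1-yl]lithium | C=CCCCCCCC[C@H]([Li])OCOC
F9 | step 7 | (4S,5S)-4-(benzyloxy)-2-[(1R)-1-(methoxymethoxy)dec-9-en-1-yl]-5-pentyloxolan-2-ol | C=CCCCCCCC[C@@H](OCOC)C1(O)C[C@H](OCc2ccccc2)[C@H](CCCCC)O1
F10 | step 7 | (2R,4S,5S)-4-(benzyloxy)-2-[(1R)-1-(methoxymethoxy)dec-9-en-1-yl]-5-pentyloxolane | C=CCCCCCCC[C@@H](OCOC)[C@H]1C[C@H](OCc2ccccc2)[C@H](CCCCC)O1
F11 | step 4 | (S)-1-hydroxyheptan-2-yl bromoacetate | BrCC(=O)O[C@@H](CCCCC)CO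
F12 | step 4 | (S)-1-oxoheptan-2-yl bromoacetate | BrCC(=O)O[C@@H](CCCCC)C=O
F13 | step 4 | (4S,5S)-4-hydroxy-5-pentyloxolan-2-one | O=C1C[C@H](O)[C@H](CCCCC)O1
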